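**Target.** 10 is 5,7-dihydroxy-6-[(2R)-2-hydroxy-3-methylbut-3-en-1-yl]-3-(4-methoxyphenyl)-4H-chromen-4-one, i.e. biochanin A carrying an (R)-CH2–CH(OH)–C(CH3)=CH2 chain on C6, the ring-A carbon between the 5-OH and 7-OH groups. In the target SMILES the centre has O > isopropenyl > CH2Ar > H, which gives R. Side-chain atoms are numbered C1' (CH2), C2' (carbinol), C3' (=C), C4' (=CH2).

## The problem

The isoflavone core is not the difficulty, because biochanin A (1) is commercial; the difficulty is to put a five-carbon chain on C6 and not on C8, both being activated CH positions of the phloroglucinol-type ring A. The usual sigmatropic prenylation (5-O-prenyl, Claisen then Cope) ends at C8, and direct C-alkylation gives C6/C8/O mixtures. The only stereocentre, C2', is isolated, and nothing in the flat, achiral core can control it, so it must come from a reagent, a catalyst or a chiral building block. C2' is a secondary allylic alcohol next to a 1,1-disubstituted alkene and lies between two phenolic oxygens (O5 and O7): acid can protonate the isopropenyl group or ionise the alcohol, after which either phenol closes a chroman or dihydrofuran ring, and hydrogenolysis would reduce the alkene. The chromone is a vinylogous ester with an electrophilic C2, so strong carbanions, hot hydroxide and alkaline peroxide (C2=C3 epoxidation, ring opening) must be avoided. The enabling feature is the unit C1'–C2', in which C1' bears an aryl carbon (C6 of ring A) and C2' bears an oxygen and an sp2 carbon (C3'); this pattern, Ar–CH2–CH(X)–alkenyl, is what a vinyl-boron "ate" complex gives when an arylpalladium adds to the vinyl terminus and an alkenyl group shifts from boron to the adjacent carbon. In addition, C6 is the only position ortho to the free, chelated 5-OH, which allows a C6-selective iodination.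

## Retrosynthesis

**10 ⇒ 9 (O5–acetyl and O7–Si bonds).** The two phenols are unmasked last. An acetate on O5 and a tert-butyldimethylsilyl ether on O7 are chosen because both fall to K2CO3/MeOH. Acid-labile or hydrogenolysable groups are excluded by the allylic alcohol and the alkene. The forward step only needs mild basic methanolysis, which the chromone and the alcohol tolerate.

**9 ⇒ 8 (C2'–O traced to C2'–B).** The hydroxyl is written as a boron substituent. Oxidation of a secondary pinacol boronate goes with retention, so the C2' configuration is decided when the C–B centre is made. 8 is an α-chiral allyl pinacol boronate, a class that is configurationally stable and not prone to 1,3-boron shift at moderate temperature.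

**8 ⇒ 4 + 7; 7 ⇒ 5 + 6 (C6–C1' and C2'–C3' cut together).** This is the key disconnection. The side chain is divided into a vinyl group (C1'–C2', from vinylboronic ester 5), an isopropenyl group (C3', C4' and the methyl, from Grignard reagent 6) and the aryl iodide 4. Against the neighbouring single cuts:
- Cutting only C6–C1' needs an enantiopure five-carbon electrophile and an aryl-metal that the chromone cannot survive.
- Cutting only C2'–C3' needs an enolisable arylacetaldehyde.
- Cutting only C2'–O needs a C6-prenyl compound that is itself hard to make.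

The double cut reduces the precursor to a flat aryl iodide plus two commercial C2/C3 alkenyl reagents. The forward reaction must (i) use the unsubstituted vinyl group as acceptor and the isopropenyl group as migrating group, (ii) differentiate the two faces of the boron-bound vinyl group under catalyst control, and (iii) tolerate an aryl iodide with two ortho oxygen substituents.

**4 ⇒ 3 ⇒ 2 ⇒ 1 (O5–acetyl, C6–I, O7–Si).** The iodide is placed by electrophilic iodination ortho to the free 5-OH, with O7 present as an ether-type substituent. The 7-OH is silylated first because it is the acidic, non-chelated phenol and reacts selectively. The 5-OH is acetylated after iodination because the free 5-OH is what directs iodine to C6.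

## Roads not taken

**Alternative 1:** (the obvious route) Cut C2'–O on a pre-installed prenyl group. Forward: 6-prenylbiochanin A, compound A1, is made and protected as its bis-silyl ether, epoxidised enantioselectively with a chiral dioxirane to the (R)-epoxide A2, and the epoxide is then isomerised to the isopropenyl carbinol with a hindered aluminium or lithium amide. Photo-oxygenation (Schenck ene) is the racemic variant.
- A1 is not directly accessible: sigmatropic prenylation from O5 ends at C8 and direct C-prenylation is unselective, so several steps are spent before the stereocentre is addressed.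
- The epoxide of A2 sits between O5 and O7 and is opened 5-exo or 6-endo whenever a phenol is unmasked or a Lewis acid is present.
- The amide bases needed for the isomerisation attack the chromone at C2.
- Singlet oxygen gives no enantiocontrol and also abstracts the benzylic hydrogen.
- Two reagent-controlled steps are needed for one stereocentre; the chosen plan sets chain and stereocentre in one operation.

**Alternative 2:** Cut C2'–C3' (carbinol–isopropenyl). Forward: after methoxymethyl protection of O7 and allylation of O5, an aromatic Claisen rearrangement (C6 is the only free ortho position) gives the 6-allyl compound A3; re-protection of O5 and oxidative cleavage give the arylacetaldehyde A4, which undergoes catalytic asymmetric Ni/Cr-mediated addition of 2-bromopropene.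
- Regiochemistry is secure, but the route takes about eight steps and a rearrangement near 190 °C.
- A4 is an enolisable α-aryl aldehyde with an ortho oxygen; it is prone to enolisation and to benzofuran formation if O5 is lost.
- The stereocentre still needs a separate step on that aldehyde, and the heat- and base-stable methoxymethyl group on O7 of A3 and A4 must later come off in acid.
- The chosen plan uses the same number of C–C bond-forming events (two) in one flask, without the aldehyde.

**Alternative 3:** Cut only C6–C1', aryl nucleophile plus chiral epoxide. Forward: the aryllithium A5, made by ortho-lithiation of 1,3,5-tris(methoxymethoxy)benzene, is converted into its cuprate and opens the vinyl epoxide A6, which is (S)-2-(prop-1-en-2-yl)oxirane, to give the alcohol A7; the isoflavone is then built by acylation and ring closure.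
- Cuprates attack vinyl epoxides by the SN2' path, so the cuprate of A5 would put the aryl group on C4' of A6.
- An aryl-metal such as A5 is incompatible with a chromone, so commercial 1 is discarded and the heterocycle must be built after the sensitive alcohol of A7 is in place, under Friedel–Crafts and ring-closure conditions.
- The C6/C8 question returns at ring closure, because either ortho oxygen of the ketone can close.
- A6 is volatile and needs its own resolution.

Key step: step 4

## Assumptions

- (Sp,Sp)-MandyPhos is assumed to deliver the (R)-boronate 8, by analogy with aryl electrophiles combined with sp2 migrating groups. If the sense is the opposite, the (Rp,Rp)-ligand is used and nothing else changes.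
- Compounds 1, 5 and 6 (as a THF solution) are taken as commercial.

## Route

Step 1
Reactants: 1 biochanin A (5,7-dihydroxy-3-(4-methoxyphenyl)-4H-chromen-4-one)
Product: 2 7-[(tert-butyldimethylsilyl)oxy]-5-hydroxy-3-(4-methoxyphenyl)-4H-chromen-4-one
Conditions: TBSCl (1.1 equiv), imidazole, DMF, 0 °C → rt
Reagents that add atoms: tert-butyldimethylsilyl chloride, CC(C)(C)[Si](C)(C)Cl
Why: Selective O-silylation; the 7-OH is the acidic, free phenol, while the 5-OH is hydrogen-bonded to the C4 carbonyl and should stay untouched with one equivalent of silyl chloride.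

Step 2
Reactants: 2 7-[(tert-butyldimethylsilyl)oxy]-5-hydroxy-3-(4-methoxyphenyl)-4H-chromen-4-one
Product: 3 7-[(tert-butyldimethylsilyl)oxy]-5-hydroxy-6-iodo-3-(4-methoxyphenyl)-4H-chromen-4-one
Conditions: BnMe3N+ ICl2− (1.05 equiv), CaCO3, CH2Cl2/MeOH, rt
Reagents that add atoms: benzyltrimethylammonium dichloroiodate, C[N+](C)(C)Cc1ccccc1.Cl[I-]Cl
Why: Electrophilic aromatic iodination; with a free 5-OH and an ether-type O7 substituent this reagent should iodinate a 5,7-dioxygenated chromone at C6, the position ortho to the free phenol, and CaCO3 buffers the HCl so the silyl ether and the anisyl ring should survive.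

Step 3
Reactants: 3 7-[(tert-butyldimethylsilyl)oxy]-5-hydroxy-6-iodo-3-(4-methoxyphenyl)-4H-chromen-4-one
Product: 4 7-[(tert-butyldimethylsilyl)oxy]-6-iodo-3-(4-methoxyphenyl)-4-oxo-4H-chromen-5-yl acetate
Conditions: Ac2O, Et3N, DMAP (cat.), CH2Cl2, rt → 40 °C
Reagents that add atoms: acetic anhydride, CC(=O)OC(C)=O
Why: DMAP-catalysed O-acylation; the small acetyl group can reach the chelated 5-OH between the peri carbonyl and the iodine, it removes the acidic proton before the borate chemistry, and it is later cleaved by the same base as the silyl ether.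

Step 4
Reactants: 4 7-[(tert-butyldimethylsilyl)oxy]-6-iodo-3-(4-methoxyphenyl)-4-oxo-4H-chromen-5-yl acetate; 5 4,4,5,5-tetramethyl-2-vinyl-1,3,2-dioxaborolane (vinylboronic acid pinacol ester); 6 isopropenylmagnesium bromide
Product: 9 7-[(tert-butyldimethylsilyl)oxy]-6-[(2R)-2-hydroxy-3-methylbut-3-en-1-yl]-3-(4-methoxyphenyl)-4-oxo-4H-chromen-5-yl acetate, via bromomagnesium isopropenyl(vinyl)(pinacolato)borate 7 (not isolated), via (R)-allylboronate 8 (not isolated)
Conditions: 5 (slight excess over 6), 6, THF, 0 °C → rt; then 4, Pd(OAc)2 (cat.), (Sp,Sp)-MandyPhos (cat.), NaOTf, THF, 60 °C; filtration through a short silica pad, crude filtrate carried on; then 30% H2O2, pH 7 phosphate buffer, THF, 0 °C → rt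
Reagents that add atoms: hydrogen peroxide, OO
Why: Enantioselective palladium-catalysed conjunctive cross-coupling of a bis(alkenyl)borate with an aryl halide, followed by stereoretentive C–B oxidation. Grignard 6 adds to boron of 5 to give the four-coordinate borate 7, kept free of residual Grignard by the slight excess of 5; NaOTf exchanges the counter-ion and removes halide so that palladium stays cationic. Pd(0)/MandyPhos inserts into the C6–I bond of 4, the arylpalladium cation binds the unsubstituted, less hindered vinyl group of 7, and the isopropenyl group shifts from boron to the internal vinyl carbon anti to palladium while Pd–C1' forms; reductive elimination then makes the C6–C1' bond and gives 8. The closest known reaction type is the MandyPhos–Pd conjunctive coupling of bis(alkenyl)borates with aryl electrophiles to α-chiral allylboronates, in its variant for Grignard-derived borates and C(sp2) halides with NaOTf. No ring is closed. The new stereocentre C2' is set by the ligand, which selects the face of the boron-bound vinyl group in the Pd–olefin complex; the anti 1,2-shift is stereospecific, and the oxidation (hydroperoxide adds to boron, C2' migrates to oxygen) retains configuration, so (R)-8 gives (R)-9. Site selectivity on the arene is fixed by the C–I bond; acceptor versus migrating group is secured by the steric difference between vinyl and the 1,1-disubstituted isopropenyl; conjunctive coupling over direct Suzuki-type transfer is secured by the chelating ligand and the halide-free cationic palladium. The silica pad removes iodide and palladium before peroxide is added, and pH 7 keeps hydroperoxide anion low so that the chromone C2=C3 bond, the acetate and the silyl ether should survive.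

Step 5
Reactants: 9 7-[(tert-butyldimethylsilyl)oxy]-6-[(2R)-2-hydroxy-3-methylbut-3-en-1-yl]-3-(4-methoxyphenyl)-4-oxo-4H-chromen-5-yl acetate
Product: 10 5,7-dihydroxy-6-[(2R)-2-hydroxy-3-methylbut-3-en-1-yl]-3-(4-methoxyphenyl)-4H-chromen-4-one
Conditions: K2CO3, MeOH, 0 °C → rt; aq. NH4Cl work-up
Reagents that add atoms: none
Why: Base-mediated methanolysis of the aryl acetate and of the aryl silyl ether (the 7-oxychromone is a good leaving group on silicon); any acetyl that shifts from O5 to the C2' oxygen is removed by the same methanolysis. The conditions are neither acidic nor reducing, so the allylic alcohol, the alkene and the C2' configuration should be untouched.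

## Compound list

1 | biochanin A, 5,7-dihydroxy-3-(4-methoxyphenyl)-4H-chromen-4-one | COc1ccc(cc1)-c1coc2cc(O)cc(O)c2c1=O | starting material
2 | 7-[(tert-butyldimethylsilyl)oxy]-5-hydroxy-3-(4-methoxyphenyl)-4H-chromen-4-one | COc1ccc(cc1)-c1coc2cc(O[Si](C)(C)C(C)(C)C)cc(O)c2c1=O | intermediate
3 | 7-[(tert-butyldimethylsilyl)oxy]-5-hydroxy-6-iodo-3-(4-methoxyphenyl)-4H-chromen-4-one | COc1ccc(cc1)-c1coc2cc(O[Si](C)(C)C(C)(C)C)c(I)c(O)c2c1=O | intermediate
4 | 7-[(tert-butyldimethylsilyl)oxy]-6-iodo-3-(4-methoxyphenyl)-4-oxo-4H-chromen-5-yl acetate | COc1ccc(cc1)-c1coc2cc(O[Si](C)(C)C(C)(C)C)c(I)c(OC(C)=O)c2c1=O | intermediate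
5 | 4,4,5,5-tetramethyl-2-vinyl-1,3,2-dioxaborolane | C=CB1OC(C)(C)C(C)(C)O1 | starting material
6 | isopropenylmagnesium bromide | C=C(C)[Mg]Br | starting material
7 | bromomagnesium isopropenyl(vinyl)(pinacolato)borate | C=C[B-]1(C(C)=C)OC(C)(C)C(C)(C)O1.[Mg+]Br | intermediate
8 | 7-[(tert-butyldimethylsilyl)oxy]-3-(4-methoxyphenyl)-6-[(2R)-3-methyl-2-(4,4,5,5-tetramethyl-1,3,2-dioxaborolan-2-yl)but-3-en-1-yl]-4-oxo-4H-chromen-5-yl acetate | C=C(C)[C@H](B1OC(C)(C)C(C)(C)O1)Cc1c(O[Si](C)(C)C(C)(C)C)cc2occ(-c3ccc(OC)cc3)c(=O)c2c1OC(C)=O | intermediate
9 | 7-[(tert-butyldimethylsilyl)oxy]-6-[(2R)-2-hydroxy-3-methylbut-3-en-1-yl]-3-(4-methoxyphenyl)-4-oxo-4H-chromen-5-yl acetate | C=C(C)[C@H](O)Cc1c(O[Si](C)(C)C(C)(C)C)cc2occ(-c3ccc(OC)cc3)c(=O)c2c1OC(C)=O | intermediate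
10 | 5,7-dihydroxy-6-[(2R)-2-hydroxy-3-methylbut-3-en-1-yl]-3-(4-methoxyphenyl)-4H-chromen-4-one | C=C(C)[C@H](O)Cc1c(O)cc2occ(-c3ccc(OC)cc3)c(=O)c2c1O | target

## Step count and risk

Total steps: 5. Longest linear sequence: 5 (from 1; reagents 5 and 6 enter in step 4).

**Step 4 (key step).** Most likely to go wrong:
- Olefin binding at an arylpalladium with two ortho oxygen substituents may be slow, so direct boron-to-palladium transfer of an alkenyl group or reduction of the C–I bond could compete.
- Iodide may re-coordinate to palladium and shut down the cationic pathway.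
- The ortho substituents may erode facial selectivity.
- Incomplete borate formation would leave Grignard reagent to attack the acetate or the chromone.

Fallback (known chemistry, changes the bond construction): from 4, Stille coupling with allyltributylstannane (Pd(PPh3)4, toluene, heat) gives 7-[(tert-butyldimethylsilyl)oxy]-3-(4-methoxyphenyl)-4-oxo-6-(prop-2-en-1-yl)-4H-chromen-5-yl acetate F1. Oxidative cleavage of the terminal alkene (OsO4 cat., NaIO4, 2,6-lutidine) gives the arylacetaldehyde F2. Catalytic asymmetric Ni/Cr-mediated addition of 2-bromopropene (CrCl2 cat., NiCl2 cat., chiral sulfonamide ligand, Mn, TMSCl) sets C2' and gives 7-[(tert-butyldimethylsilyl)oxy]-3-(4-methoxyphenyl)-6-{(2R)-3-methyl-2-[(trimethylsilyl)oxy]but-3-en-1-yl}-4-oxo-4H-chromen-5-yl acetate F3. Brief treatment with aqueous citric acid in THF removes the trimethylsilyl group and returns to the route at 9.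

**Step 2.** Most likely to go wrong: competing substitution at C8 or double iodination, and methanolysis of the silyl ether, which would release the 7-OH and remove the regiocontrol.

Fallback (sigmatropic delivery instead of electrophilic substitution): from 2, O5-allylation (allyl bromide, K2CO3, acetone, reflux) gives the 5-O-allyl ether F4. Aromatic Claisen rearrangement (N,N-diethylaniline, about 190 °C) can only reach C6 and gives the 6-allyl-5-hydroxy compound F5. Acetylation (Ac2O, DMAP) gives the acetate F1, which continues through the aldehyde F2 and the silyl ether F3 as described for step 4 and comes back to the route at 9.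

**Step 3.** Most likely to go wrong: slow acylation of the chelated 5-OH flanked by iodine, with silyl loss or acyl scrambling on prolonged heating.

Fallback (irreversible phenoxide alkylation instead of acylation, with a different end-game): from 3, NaH then MOMCl in DMF gives the 5-O-methoxymethyl ether F6. The coupling conditions of step 4 then give the allylboronate F7, and the buffered peroxide oxidation gives the alcohol F8. K2CO3/MeOH removes the silyl group to give the 7-hydroxy compound F9. The 5-O-MOM group, activated by the peri carbonyl, is removed with dilute HCl in MeOH at rt, short enough to spare the allylic alcohol; this returns to the route at 10.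

## Further compounds

F1 | step 4 | 7-[(tert-butyldimethylsilyl)oxy]-3-(4-methoxyphenyl)-4-oxo-6-(prop-2-en-1-yl)-4H-chromen-5-yl acetate | C=CCc1c(O[Si](C)(C)C(C)(C)C)cc2occ(-c3ccc(OC)cc3)c(=O)c2c1OC(C)=O
F2 | step 4 | 7-[(tert-butyldimethylsilyl)oxy]-3-(4-methoxyphenyl)-4-oxo-6-(2-oxoethyl)-4H-chromen-5-yl acetate | O=CCc1c(O[Si](C)(C)C(C)(C)C)cc2occ(-c3ccc(OC)cc3)c(=O)c2c1OC(C)=O
F3 | step 4 | 7-[(tert-butyldimethylsilyl)oxy]-3-(4-methoxyphenyl)-6-{(2R)-3-methyl-2-[(trimethylsilyl)oxy]but-3-en-1-yl}-4-oxo-4H-chromen-5-yl acetate | C=C(C)[C@H](O[Si](C)(C)C)Cc1c(O[Si](C)(C)C(C)(C)C)cc2occ(-c3ccc(OC)cc3)c(=O)c2c1OC(C)=O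
F4 | step 2 | 7-[(tert-butyldimethylsilyl)oxy]-3-(4-methoxyphenyl)-5-(prop-2-en-1-yloxy)-4H-chromen-4-one | C=CCOc1cc(O[Si](C)(C)C(C)(C)C)cc2occ(-c3ccc(OC)cc3)c(=O)c12
F5 | step 2 | 7-[(tert-butyldimethylsilyl)oxy]-5-hydroxy-3-(4-methoxyphenyl)-6-(prop-2-en-1-yl)-4H-chromen-4-one | C=CCc1c(O[Si](C)(C)C(C)(C)C)cc2occ(-c3ccc(OC)cc3)c(=O)c2c1O
F6 | step 3 | 7-[(tert-butyldimethylsilyl)oxy]-6-iodo-5-(methoxymethoxy)-3-(4-methoxyphenyl)-4H-chromen-4-one | COCOc1c(I)c(O[Si](C)(C)C(C)(C)C)cc2occ(-c3ccc(OC)cc3)c(=O)c12
F7 | step 3 | 7-[(tert-butyldimethylsilyl)oxy]-5-(methoxymethoxy)-3-(4-methoxyphenyl)-6-[(2R)-3-methyl-2-(4,4,5,5-tetramethyl-1,3,2-dioxaborolan-2-yl)but-3-en-1-yl]-4H-chromen-4-one | C=C(C)[C@H](B1OC(C)(C)C(C)(C)O1)Cc1c(O[Si](C)(C)C(C)(C)C)cc2occ(-c3ccc(OC)cc3)c(=O)c2c1OCOC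
F8 | step 3 | 7-[(tert-butyldimethylsilyl)oxy]-6-[(2R)-2-hydroxy-3-methylbut-3-en-1-yl]-5-(methoxymethoxy)-3-(4-methoxyphenyl)-4H-chromen-4-one | C=C(C)[C@H](O)Cc1c(O[Si](C)(C)C(C)(C)C)cc2occ(-c3ccc(OC)cc3)c(=O)c2c1OCOC
F9 | step 3 | 7-hydroxy-6-[(2R)-2-hydroxy-3-methylbut-3-en-1-yl]-5-(methoxymethoxy)-3-(4-methoxyphenyl)-4H-chromen-4-one | C=C(C)[C@H](O)Cc1c(O)cc2occ(-c3ccc(OC)cc3)c(=O)c2c1OCOC
A1 | alternative 1 | 6-prenylbiochanin A, 5,7-dihydroxy-3-(4-methoxyphenyl)-6-(3-methylbut-2-en-1-yl)-4H-chromen-4-one | CC(C)=CCc1c(O)cc2occ(-c3ccc(OC)cc3)c(=O)c2c1O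
A2 | alternative 1 | 5,7-bis[(tert-butyldimethylsilyl)oxy]-6-{[(2R)-3,3-dimethyloxiran-2-yl]methyl}-3-(4-methoxyphenyl)-4H-chromen-4-one | CC1(C)O[C@@H]1Cc1c(O[Si](C)(C)C(C)(C)C)cc2occ(-c3ccc(OC)cc3)c(=O)c2c1O[Si](C)(C)C(C)(C)C
A3 | alternative 2 | 5-hydroxy-7-(methoxymethoxy)-3-(4-methoxyphenyl)-6-(prop-2-en-1-yl)-4H-chromen-4-one | C=CCc1c(OCOC)cc2occ(-c3ccc(OC)cc3)c(=O)c2c1O
A4 | alternative 2 | 7-(methoxymethoxy)-3-(4-methoxyphenyl)-4-oxo-6-(2-oxoethyl)-4H-chromen-5-yl acetate | O=CCc1c(OCOC)cc2occ(-c3ccc(OC)cc3)c(=O)c2c1OC(C)=O
A5 | alternative 3 | 2-lithio-1,3,5-tris(methoxymethoxy)benzene | [Li]c1c(OCOC)cc(OCOC)cc1OCOC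
A6 | alternative 3 | (S)-2-(prop-1-en-2-yl)oxirane | C=C(C)[C@H]1CO1
A7 | alternative 3 | (2R)-3-methyl-1-[2,4,6-tris(methoxymethoxy)phenyl]but-3-en-2-ol | C=C(C)[C@H](O)Cc1c(OCOC)cc(OCOC)cc1OCOC
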